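## Structural features

The target is a B-type procyanidin trimer of three flavan-3-ol (2-arylchroman) units. An upper (−)-epicatechin 3-O-gallate is bonded through C4 to C6 of a central epicatechin 3-O-gallate, whose own C4 is bonded to C8 of a lower (+)-catechin. Both interflavan bonds are diarylmethine C–C bonds and both stand trans to the neighbouring C3 oxygen (4β). There are eight stereocentres: the contiguous triads C2/C3/C4 (2,3-cis, 3,4-trans) of the upper and central units and the trans pair C2/C3 of the lower unit. Fragile features are the eighteen free phenols (oxidation), the two gallate esters (base, acyl transfer), the acid-labile interflavan bonds, and the benzylic C2–O1 bonds, which can open to quinone methides and epimerise. The real difficulty is ring A of the central unit: a pentasubstituted phloroglucinol carrying the upper unit at C6 between O5 and O7 and hydrogen at C8, whereas electrophilic substitution of a flavan prefers C8. The key step assembles this ring instead of substituting it: C6, C7, C8 and C8a come from a cyclobutenone that already bears the upper unit, and C4a and C5 from an ynol ether that already bears C4 with the lower unit. The only oxygen left free is the one on C8a, para to C6, which is the oxygen that must become O1 of the central pyran ring.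

## Logic of the disconnections

35 ⇒ 34 ⇒ 33. The eighteen O–benzyl bonds and the O–Si bond at C5 of the central unit are cut. Benzyl ethers allow one neutral hydrogenolysis at the end; the silyl ether at C5 is the trace of the ynol ether and keeps that phenol masked during acylation. The forward steps must be neutral or buffered because of the esters and the oxidisable polyphenol.

33 ⇒ 32 + 3. The ester C–O bond at C3 of the central unit is cut. The second gallate is added late because it would not survive the organolithium and peroxide chemistry used to make the ynol ether. The forward step has to acylate a hindered axial alcohol, the only free hydroxyl of 32.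

32 ⇒ 31 ⇒ 30. The O1–C2 bond of the central unit is cut to a phenol and a benzylic alcohol. The phenol is the one delivered by the annulation. The closure is an SN2 etherification, so C2 is carried in the opposite configuration. Both chain hydroxyls carry triethylsilyl groups, which leave together under conditions that spare the aryl silyl ether. Two identical groups also make any 1,2-silyl migration harmless.

30 ⇒ 8 + 25. The C4a–C8a and C5–C6 bonds are cut and the whole of ring A of the central unit is taken apart. This separates the trimer into an upper-unit piece and a central-chain/lower-unit piece of similar size and removes the 6-versus-8 question. The forward step needs only the inherent polarity of a vinylketene and an ynol ether, plus thermal stability of the ethers and esters.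

8 ⇒ 7 ⇒ 5 + 6, and 5 ⇒ 4. The bond from C4 of the upper unit to C2 of the four-membered ring is cut, then the enol ether O–benzyl bond, then the C4–O bond of the activating ether. Alkylating the dione itself (a strong carbon nucleophile as its enol) and benzylating afterwards is preferred to alkylating a weakly nucleophilic enol ether; because the dione is symmetrical, O-benzylation can give only one product. The forward steps must deliver both the alkoxy group and the carbon nucleophile trans to the 3-ester.

4 ⇒ 2 + 3, and 2 ⇒ 1. The ester C–O bond at C3 of the upper unit is cut, then the four aryl O–benzyl bonds. Etherifying only the four phenols of the flavan and attaching the gallate as its preformed tribenzyl ether keeps the base-labile ester out of the alkylation, and the same acid 3 serves again for the central unit. C2 and C3 of the upper unit come from the chiral pool. The forward steps must leave the secondary hydroxyl free during the etherification and must not epimerise C2.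

25 ⇒ 22 (through 23 and 24), and 22 ⇒ 21 ⇒ 18 + 19 (through 20). The ynol C–O bond is cut back to a terminal alkyne, then the C2–aryl bond of the future ring B. The aldehyde addition must give the 1,2-anti (erythro) carbinol.

18 ⇒ 17 ⇒ 16 ⇒ 11 + 15, and 11 ⇒ 9 (through 10). The C4–C8 bond between the central chain and the lower unit is cut to an electron-rich arene and a cis-alkynyl epoxide. The epoxide fixes C3 and, by inversion, C4 of the central unit. The forward step must attack the propargylic carbon at C8 of the arene with clean inversion.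

15 ⇒ 14 ⇒ 13 ⇒ 12. The epoxide oxygen is removed to a (Z)-enynol, made from a (Z)-iodoacrylate by C–C coupling and reduction. The forward steps must keep the Z geometry and set both epoxide carbons by reagent control.

## Other disconnections considered

Alternative 1: The cut is at C2 of the upper unit, where the C2–C3 and C2–aryl bonds are both made at a boron-bearing carbon. In the forward sense the C3 boronic ester A1 is homologated with a dichloromethyl carbenoid (zinc-halide-assisted 1,2-shift of C3), and the α-chloro boronate is then substituted by the aryl Grignard reagent 20 through a second 1,2-shift, giving the C2 boronic ester A2 (Matteson homologation).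
- In favour: C2 is set by the chiral diol on boron, independent of substrate bias, and the C–B bond is a direct precursor of the C2–O bond. The diarylmethine already carries a symmetrical phloroglucinol ring as the future central ring A.
- Against: the triad it builds is the one that the chiral-pool flavan 1 delivers in three routine steps (steps 1 to 3). After A2 the upper pyran must still be closed, the ether at C3 exchanged for the gallate, and the central and lower units built onto a ring that stops being symmetrical once one oxygen is differentiated.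
- Comparison: for security at a benzylic C2 centre this alternative is the better one, since it needs no SN2 inversion at an ionisable benzylic alcohol (step 18 of the chosen plan). On the central ring A it offers no mechanistic regiocontrol comparable to step 16, and it is clearly longer.

Alternative 2: The cut is at O1–C2 and C3–C4 of the upper pyran. In the forward sense a bulky chiral phosphoric acid dehydrates the benzhydrol A3 to an ortho-quinone methide, which adds the (Z)-enol gallate A4 in an inverse-demand [4+2] cycloaddition to give A5.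
- In favour: one step closes the ring, sets three stereocentres and installs the gallate, with the 2,3-cis relation coming from the Z geometry. The aryl group on C4 of A5 is symmetrical about its axis and its para oxygen is marked by the allyl group, so the 4→6 linkage is fixed by symmetry.
- Against: enol esters are electron-poor partners for quinone methides compared with enol ethers, the Z-enol ester is configurationally labile, the endo/exo preference must deliver 3,4-trans, and the catalyst has to control centres that 1 provides for nothing. The central pyran then still has to be annulated onto the phenol.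
- Comparison: on the regiochemistry of the central ring A it is the equal of the chosen plan, and it avoids heating a large fragment. On convergence of the upper unit it is better, because the ester comes in with the ring. On stereochemical risk and total step count it is worse.

Alternative 3: The cut is at C3–C4 and at the acyl C–O bond that stands for O1–C2 of the central unit. In the forward sense base turns the ortho-hydroxybenzylic carbinol A6 into an ortho-quinone methide; the ammonium enolate formed from a mixed anhydride of allyloxyacetic acid and a chiral isothiourea adds to C4, and the phenoxide then acylates, releasing the catalyst and giving the trans-3,4-dihydrocoumarin A7.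
- In favour: C3 and C4 of the central unit are set in one catalytic step with the trans relation typical of this annulation, the bond to the lower unit is already present, and the lactone carbonyl is the handle for ring B.
- Against: A6 already contains the fully substituted central ring A with the upper unit at C6, so the hardest problem is presupposed, not solved. The quinone methide is very hindered, and the catalyst must override two resident flavan units. Turning the lactone into a 2,3-cis 2-aryl pyran needs aryl addition and a stereoselective reduction, and the allyl ethers must later be exchanged for gallates.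
- Comparison: for C3/C4 of the central unit it is better than the chosen plan (one catalytic step against the sequence of steps 7 to 10). For C2 it is at best equal. For the construction of ring A and for the number of steps after its key step it is worse.

Key step: step 16

Remark on the chemistry: C2 of the central unit is carried from step 13 to step 18 in the configuration opposite to that of 35, because the ring closure inverts it. All other centres of 8, 25 and 30 have the configuration of 35; the structures of the key-step precursors and product were compared with the target centre by centre and need no correction. Compounds 3, 6, 12 and 19 are taken as purchasable.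

## Steps

Step 1
Reactants: 1 (−)-epicatechin
Product: 2 5,7,3',4'-tetra-O-benzyl-(−)-epicatechin
Conditions: BnBr (4.2 equiv), K2CO3, DMF, 0 °C → rt, N2
Reagents that add atoms: benzyl bromide, BrCc1ccccc1
Why: Williamson etherification of the four phenols; carbonate is too weak a base to deprotonate the secondary 3-hydroxyl, which therefore stays free, and low temperature with exclusion of air limits C2 epimerisation through a ring B quinone methide; no stereocentre is involved.

Step 2
Reactants: 2 5,7,3',4'-tetra-O-benzyl-(−)-epicatechin; 3 3,4,5-tris(benzyloxy)benzoic acid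
Product: 4 hepta-O-benzyl-(−)-epicatechin 3-O-gallate
Conditions: 3 (1.5 equiv), DCC, DMAP, CH2Cl2, rt
Reagents that add atoms: none
Why: Steglich esterification of the only free hydroxyl through the acylpyridinium ion; the C3–O bond of the alcohol is not broken, so the configuration is retained, and the neutral conditions do not open the pyran ring.

Step 3
Reactants: 4 hepta-O-benzyl-(−)-epicatechin 3-O-gallate
Product: 5 (2R,3R,4S)-4-(2-ethoxyethoxy) derivative of 4
Conditions: DDQ, HOCH2CH2OEt, CH2Cl2, rt
Reagents that add atoms: 2-ethoxyethanol, CCOCCO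
Why: DDQ benzylic oxidation: hydride is abstracted from C4, which is activated by the 5,7-dialkoxy ring A, and the cation is trapped by the alcohol on the face trans to the 3-O-gallate (steric shielding and acyloxonium bridging), which sets C4 as 4β.

Step 4
Reactants: 5 (2R,3R,4S)-4-(2-ethoxyethoxy) derivative of 4; 6 cyclobutane-1,3-dione
Product: 7 3-hydroxy-2-(hepta-O-benzyl-epicatechin-gallate-4β-yl)cyclobut-2-en-1-one
Conditions: 6 (3 equiv), Yb(OTf)3 (10 mol %), CH2Cl2, 0 °C → rt
Reagents that add atoms: none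
Why: Lewis-acid ionisation of the C4 ether regenerates the benzylic cation, which is C-alkylated at C2 of the enol form of the dione (Friedel–Crafts-type alkylation of a 1,3-dicarbonyl); attack anti to the 3-O-gallate again gives 4β, and any O-alkylation is reversible under the conditions.

Step 5
Reactants: 7 3-hydroxy-2-(hepta-O-benzyl-epicatechin-gallate-4β-yl)cyclobut-2-en-1-one
Product: 8 3-benzyloxy-2-(hepta-O-benzyl-epicatechin-gallate-4β-yl)cyclobut-2-en-1-one
Conditions: BnOH, PPh3, DIAD, THF, 0 °C → rt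
Reagents that add atoms: benzyl alcohol, OCc1ccccc1
Why: Mitsunobu O-alkylation of an acidic enol (vinylogous acid); the two oxygens of the 2-substituted dione are equivalent by tautomerism, so only one enol ether can form, and the neutral conditions spare the ester.

Step 6
Reactants: 9 (+)-catechin
Product: 11 3,5,7,3',4'-penta-O-benzyl-(+)-catechin, via tetra-O-benzylcatechin 10 (not isolated)
Conditions: BnBr, K2CO3, DMF, rt; then NaH, 0 °C → rt
Reagents that add atoms: benzyl bromide, BrCc1ccccc1
Why: Two-stage Williamson etherification: carbonate benzylates the four phenols, and hydride then alkylates the secondary 3-hydroxyl once no phenolate is left that could open the pyran ring; the stereocentres are untouched.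

Step 7
Reactants: 12 ethyl (Z)-3-iodoacrylate
Product: 13 ethyl (Z)-pent-2-en-4-ynoate
Conditions: HC≡CMgBr, ZnBr2, THF, 0 °C; then 12, Pd(PPh3)4 (5 mol %), rt
Reagents that add atoms: ethynylmagnesium bromide, C#C[Mg]Br
Why: Negishi coupling of an alkynylzinc halide with an alkenyl iodide at zerovalent palladium proceeds with retention of the Z geometry and gives the terminal enyne directly.

Step 8
Reactants: 13 ethyl (Z)-pent-2-en-4-ynoate
Product: 14 (Z)-pent-2-en-4-yn-1-ol
Conditions: i-Bu2AlH (2.2 equiv), CH2Cl2, −78 °C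
Reagents that add atoms: none
Why: 1,2-Reduction of the conjugated ester by the aluminium hydride; at −78 °C neither the Z-alkene nor the terminal alkyne is hydroaluminated.

Step 9
Reactants: 14 (Z)-pent-2-en-4-yn-1-ol
Product: 15 [(2S,3R)-3-ethynyloxiran-2-yl]methanol (cis-epoxide)
Conditions: Ti(OiPr)4 (10 mol %), L-(+)-DIPT (12 mol %), t-BuOOH, 4 Å MS, CH2Cl2, −20 °C
Reagents that add atoms: tert-butyl hydroperoxide, CC(C)(C)OO
Why: Sharpless asymmetric epoxidation; the L-(+)-tartrate complex delivers oxygen to the face of the (Z)-allylic alcohol that gives the (2S,3R) cis-epoxide, so both new centres are set by the catalyst, and any minor enantiomer becomes a separable diastereomer in step 10.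

Step 10
Reactants: 11 3,5,7,3',4'-penta-O-benzyl-(+)-catechin; 15 [(2S,3R)-3-ethynyloxiran-2-yl]methanol
Product: 16 (2R,3R)-3-(penta-O-benzylcatechin-8-yl)pent-4-yne-1,2-diol
Conditions: 15 (1.5 equiv), BF3·OEt2 (0.3 equiv), CH2Cl2, −78 → −30 °C
Reagents that add atoms: none
Why: Lewis-acid-promoted Friedel–Crafts alkylation of an electron-rich arene by an epoxide: the activated oxirane is opened at the propargylic carbon (the more polarised C–O bond) by C8 of 11, the most nucleophilic and less hindered ring A position, from the rear; inversion at that carbon of the cis-epoxide gives the arrangement that becomes 3,4-trans in the central unit, while the carbinol carbon is untouched.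

Step 11
Reactants: 16 (2R,3R)-3-(penta-O-benzylcatechin-8-yl)pent-4-yne-1,2-diol
Product: 17 (2R,3R)-3-(penta-O-benzylcatechin-8-yl)-1,2-bis(triethylsilyloxy)pent-4-yne
Conditions: Et3SiOTf, 2,6-lutidine, CH2Cl2, −78 → 0 °C
Reagents that add atoms: triethylsilyl triflate, CC[Si](CC)(CC)OS(=O)(=O)C(F)(F)F
Why: Silylation of the primary and the hindered secondary hydroxyl with the reactive silyl triflate; triethylsilyl is chosen because the primary ether can be oxidised directly in step 12 and the secondary one can later be removed without touching an aryl silyl ether.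

Step 12
Reactants: 17 (2R,3R)-3-(penta-O-benzylcatechin-8-yl)-1,2-bis(triethylsilyloxy)pent-4-yne
Product: 18 (2R,3R)-3-(penta-O-benzylcatechin-8-yl)-2-(triethylsilyloxy)pent-4-ynal
Conditions: (COCl)2, DMSO, CH2Cl2, −78 → −40 °C; Et3N, −78 → 0 °C; used crude
Reagents that add atoms: none
Why: Swern oxidation applied to a bis-silyl ether: the activated sulfoxide attacks the unhindered primary triethylsilyl ether, chloride removes silicon, and the alkoxysulfonium ylide collapses to the aldehyde, while the hindered secondary silyl ether is inert; low temperature and immediate use protect the α-centre.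

Step 13
Reactants: 18 (2R,3R)-3-(penta-O-benzylcatechin-8-yl)-2-(triethylsilyloxy)pent-4-ynal; 19 4-bromo-1,2-bis(benzyloxy)benzene
Product: 21 (1S,2R,3R)-1-[3,4-bis(benzyloxy)phenyl]-3-(penta-O-benzylcatechin-8-yl)-2-(triethylsilyloxy)pent-4-yn-1-ol, via arylmagnesium bromide 20 (not isolated)
Conditions: 19, Mg, THF, reflux; then 18, THF, −78 °C (3 equiv of 20)
Reagents that add atoms: none
Why: Grignard addition to an α-silyloxy aldehyde under Felkin–Anh (Cornforth) control: the non-chelating silyloxy group lies anti to the incoming aryl group, which should give the 1,2-anti (erythro) carbinol, (S) at the new centre; one equivalent of reagent is consumed by the acetylenic C–H.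

Step 14
Reactants: 21 (1S,2R,3R)-1-[3,4-bis(benzyloxy)phenyl]-3-(penta-O-benzylcatechin-8-yl)-2-(triethylsilyloxy)pent-4-yn-1-ol
Product: 22 (1S,2R,3R)-1-[3,4-bis(benzyloxy)phenyl]-3-(penta-O-benzylcatechin-8-yl)-1,2-bis(triethylsilyloxy)pent-4-yne
Conditions: Et3SiCl, imidazole, DMAP (cat.), CH2Cl2, rt
Reagents that add atoms: chlorotriethylsilane, CC[Si](Cl)(CC)CC
Why: Silylation of the benzylic secondary alcohol; with the same group on both oxygens a 1,2-silyl shift during step 13 has no consequence.

Step 15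
Reactants: 22 (1S,2R,3R)-1-[3,4-bis(benzyloxy)phenyl]-3-(penta-O-benzylcatechin-8-yl)-1,2-bis(triethylsilyloxy)pent-4-yne
Product: 25 (3R,4R,5S)-5-[3,4-bis(benzyloxy)phenyl]-3-(penta-O-benzylcatechin-8-yl)-4,5-bis(triethylsilyloxy)-1-(triisopropylsilyloxy)pent-1-yne, via lithium acetylide 23 (not isolated), via lithium ynolate 24 (not isolated)
Conditions: n-BuLi (1.05 equiv), THF, −78 °C; LiOOt-Bu (from t-BuOOH and LiN(SiMe3)2), −78 → 0 °C; i-Pr3SiOTf, −78 °C
Reagents that add atoms: tert-butyl hydroperoxide (as its lithium salt), CC(C)(C)OO; triisopropylsilyl triflate, CC(C)[Si](C(C)C)(C(C)C)OS(=O)(=O)C(F)(F)F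
Why: The acetylenic C–H is by far the most acidic and is removed first; the acetylide is oxidised at carbon by the electrophilic peroxide oxygen to the lithium ynolate, which the hard, bulky silyl triflate traps on oxygen to give an isolable ynol silyl ether; with one equivalent of base at −78 °C the propargylic centre is not touched.

Step 16
Reactants: 8 3-benzyloxy-2-(hepta-O-benzyl-epicatechin-gallate-4β-yl)cyclobut-2-en-1-one; 25 (3R,4R,5S)-5-[3,4-bis(benzyloxy)phenyl]-3-(penta-O-benzylcatechin-8-yl)-4,5-bis(triethylsilyloxy)-1-(triisopropylsilyloxy)pent-1-yne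
Product: 30 ring-A phenol of the central unit (C8a–OH free; C5–OSi(i-Pr)3; C7–OBn; upper unit at C6; open C4–C3–C2 chain at C4a), via vinylketene 26 (not isolated), via vinylcyclobutenone 27 (not isolated), via dienylketene 28 (not isolated), via cyclohexadienone 29 (not isolated)
Conditions: 25 (1.2 equiv), toluene (degassed, 0.05 M), 80 → 110 °C, sealed tube, argon
Reagents that add atoms: none
Why: This is a Danheiser benzannulation of a cyclobutenone with a siloxyalkyne, the known route to resorcinol derivatives. Heating opens 8 by a conrotatory 4π-electrocyclic reaction to the vinylketene 26. The ketene carbonyl carbon (electrophilic) bonds to the β-carbon of the ynol ether (nucleophilic, the one carrying C4) and the ketene α-carbon to the silyloxy carbon in a regiospecific [2+2] cycloaddition, which gives 27 and creates the C4a–C8a and C5–C6 bonds. 27 reopens (4π) to the dienylketene 28, which closes between the ketene carbon and the terminal methylene to the cyclohexadienone 29, and tautomerisation gives the phenol 30; the one new ring, ring A of the central unit, is therefore closed by a 6π-electrocyclic (disrotatory) ring closure. No stereocentre is created: the quaternary carbon of 27 is transient, and none of the eight existing centres is exposed to acid, base or an adjacent carbonyl in this neutral thermal cascade. The only selectivity needed is regiochemical, and it is fixed by the polarity of the ketene–ynol ether pair, which puts the upper unit between the silyloxy and benzyloxy carbons and the chain next to the only free phenol, para to the upper unit. Benzyl ethers, the ester and the alkyl silyl ethers are inert in toluene at this temperature, and a slight excess of 25 with moderate dilution keeps the ketene from being consumed by the phenolic product.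

Step 17
Reactants: 30 ring-A phenol of the central unit
Product: 31 phenol-diol (C2–OH and C3–OH of the central chain free; C5–OSi(i-Pr)3 kept)
Conditions: HF·pyridine, pyridine, THF, 0 °C → rt
Reagents that add atoms: none
Why: Buffered hydrogen fluoride cleaves the two alkyl triethylsilyl ethers much faster than the aryl triisopropylsilyl ether, and no nucleophilic solvent is present that could solvolyse the electron-rich benzylic alcohol.

Step 18
Reactants: 31 phenol-diol
Product: 32 protected trimer with closed central pyran ring (2R,3R,4β), free central C3–OH and C5–OSi(i-Pr)3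
Conditions: PPh3, DIAD, THF, 0 °C
Reagents that add atoms: none
Why: Intramolecular Mitsunobu etherification: the phenol, the only acidic O–H, is deprotonated by the betaine, the less hindered benzylic hydroxyl is activated as the oxyphosphonium ion, and the phenoxide displaces it in a 6-exo-tet SN2 closure with inversion, which turns the (S)-carbinol into (2R) and gives the 2,3-cis ring; the C3 hydroxyl, flanked by the diarylmethine, is neither acidic nor accessible enough to compete.

Step 19
Reactants: 32 protected trimer with free central C3–OH; 3 3,4,5-tris(benzyloxy)benzoic acid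
Product: 33 fully protected trimer bis-gallate (C5–OSi(i-Pr)3 on the central unit)
Conditions: 3, DCC, DMAP, CH2Cl2, rt
Reagents that add atoms: none
Why: Steglich esterification of the only free hydroxyl; the acylpyridinium intermediate reaches the hindered axial C3 alcohol, and no stereocentre is involved.

Step 20
Reactants: 33 fully protected trimer bis-gallate
Product: 34 octadeca-O-benzyl trimer bis-gallate with free C5–OH on the central unit
Conditions: Bu4NF, AcOH, THF, 0 °C
Reagents that add atoms: none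
Why: Fluoride cleaves the aryl silyl ether, and acetic acid buffers the phenoxide so that the gallate esters are not transesterified.

Step 21
Reactants: 34 octadeca-O-benzyl trimer bis-gallate
Product: 35 CNP0112921.1
Conditions: H2 (1 atm), Pd(OH)2/C, THF/MeOH/H2O, rt
Reagents that add atoms: none
Why: Hydrogenolysis of all eighteen benzyl ethers under neutral conditions leaves the esters, the interflavan bonds and all eight stereocentres unchanged.

## Compound list

1 | (−)-epicatechin | O[C@@H]1Cc2c(O)cc(O)cc2O[C@@H]1c1ccc(O)c(O)c1 | starting material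
2 | 5,7,3',4'-tetra-O-benzyl-(−)-epicatechin, (2R,3R) | O[C@@H]1Cc2c(OCc9ccccc9)cc(OCc9ccccc9)cc2O[C@@H]1c1ccc(OCc9ccccc9)c(OCc9ccccc9)c1 | intermediate
3 | 3,4,5-tris(benzyloxy)benzoic acid | OC(=O)c1cc(OCc9ccccc9)c(OCc9ccccc9)c(OCc9ccccc9)c1 | starting material
4 | hepta-O-benzyl-(−)-epicatechin 3-O-gallate, (2R,3R) | O=C(O[C@@H]1Cc2c(OCc9ccccc9)cc(OCc9ccccc9)cc2O[C@@H]1c1ccc(OCc9ccccc9)c(OCc9ccccc9)c1)c1cc(OCc9ccccc9)c(OCc9ccccc9)c(OCc9ccccc9)c1 | intermediate
5 | (2R,3R,4S)-4-(2-ethoxyethoxy) derivative of 4 (4β) | O=C(O[C@@H]1[C@@H](OCCOCC)c2c(OCc9ccccc9)cc(OCc9ccccc9)cc2O[C@@H]1c1ccc(OCc9ccccc9)c(OCc9ccccc9)c1)c1cc(OCc9ccccc9)c(OCc9ccccc9)c(OCc9ccccc9)c1 | intermediate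
6 | cyclobutane-1,3-dione | O=C1CC(=O)C1 | starting material
7 | 3-hydroxy-2-(hepta-O-benzyl-epicatechin-gallate-4β-yl)cyclobut-2-en-1-one | O=C(O[C@@H]1[C@@H](C2=C(O)CC2=O)c2c(OCc9ccccc9)cc(OCc9ccccc9)cc2O[C@@H]1c1ccc(OCc9ccccc9)c(OCc9ccccc9)c1)c1cc(OCc9ccccc9)c(OCc9ccccc9)c(OCc9ccccc9)c1 | intermediate
8 | 3-benzyloxy-2-(hepta-O-benzyl-epicatechin-gallate-4β-yl)cyclobut-2-en-1-one | O=C(O[C@@H]1[C@@H](C2=C(OCc9ccccc9)CC2=O)c2c(OCc9ccccc9)cc(OCc9ccccc9)cc2O[C@@H]1c1ccc(OCc9ccccc9)c(OCc9ccccc9)c1)c1cc(OCc9ccccc9)c(OCc9ccccc9)c(OCc9ccccc9)c1 | intermediate (precursor of the key step)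
9 | (+)-catechin | O[C@H]1Cc2c(O)cc(O)cc2O[C@@H]1c1ccc(O)c(O)c1 | starting material
10 | 5,7,3',4'-tetra-O-benzyl-(+)-catechin | O[C@H]1Cc2c(OCc9ccccc9)cc(OCc9ccccc9)cc2O[C@@H]1c1ccc(OCc9ccccc9)c(OCc9ccccc9)c1 | intermediate (not isolated)
11 | 3,5,7,3',4'-penta-O-benzyl-(+)-catechin | O(Cc9ccccc9)[C@H]1Cc2c(OCc9ccccc9)cc(OCc9ccccc9)cc2O[C@@H]1c1ccc(OCc9ccccc9)c(OCc9ccccc9)c1 | intermediate
12 | ethyl (Z)-3-iodoacrylate | CCOC(=O)/C=C\I | starting material
13 | ethyl (Z)-pent-2-en-4-ynoate | CCOC(=O)/C=C\C#C | intermediate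
14 | (Z)-pent-2-en-4-yn-1-ol | OC/C=C\C#C | intermediate
15 | [(2S,3R)-3-ethynyloxiran-2-yl]methanol | C#C[C@H]1O[C@H]1CO | intermediate
16 | (2R,3R)-3-(penta-O-benzylcatechin-8-yl)pent-4-yne-1,2-diol | C#C[C@H](c1c(OCc9ccccc9)cc(OCc9ccccc9)c2c1O[C@H](c1ccc(OCc9ccccc9)c(OCc9ccccc9)c1)[C@@H](OCc9ccccc9)C2)[C@@H](O)CO | intermediate
17 | (2R,3R)-3-(penta-O-benzylcatechin-8-yl)-1,2-bis(triethylsilyloxy)pent-4-yne | C#C[C@H](c1c(OCc9ccccc9)cc(OCc9ccccc9)c2c1O[C@H](c1ccc(OCc9ccccc9)c(OCc9ccccc9)c1)[C@@H](OCc9ccccc9)C2)[C@@H](O[Si](CC)(CC)CC)CO[Si](CC)(CC)CC | intermediate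
18 | (2R,3R)-3-(penta-O-benzylcatechin-8-yl)-2-(triethylsilyloxy)pent-4-ynal | C#C[C@H](c1c(OCc9ccccc9)cc(OCc9ccccc9)c2c1O[C@H](c1ccc(OCc9ccccc9)c(OCc9ccccc9)c1)[C@@H](OCc9ccccc9)C2)[C@@H](O[Si](CC)(CC)CC)C=O | intermediate
19 | 4-bromo-1,2-bis(benzyloxy)benzene | Brc1ccc(OCc9ccccc9)c(OCc9ccccc9)c1 | starting material
20 | 3,4-bis(benzyloxy)phenylmagnesium bromide | Br[Mg]c1ccc(OCc9ccccc9)c(OCc9ccccc9)c1 | intermediate (not isolated)
21 | (1S,2R,3R)-1-[3,4-bis(benzyloxy)phenyl]-3-(penta-O-benzylcatechin-8-yl)-2-(triethylsilyloxy)pent-4-yn-1-ol | C#C[C@H](c1c(OCc9ccccc9)cc(OCc9ccccc9)c2c1O[C@H](c1ccc(OCc9ccccc9)c(OCc9ccccc9)c1)[C@@H](OCc9ccccc9)C2)[C@@H](O[Si](CC)(CC)CC)[C@@H](O)c1ccc(OCc9ccccc9)c(OCc9ccccc9)c1 | intermediate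
22 | (1S,2R,3R)-1-[3,4-bis(benzyloxy)phenyl]-3-(penta-O-benzylcatechin-8-yl)-1,2-bis(triethylsilyloxy)pent-4-yne | C#C[C@H](c1c(OCc9ccccc9)cc(OCc9ccccc9)c2c1O[C@H](c1ccc(OCc9ccccc9)c(OCc9ccccc9)c1)[C@@H](OCc9ccccc9)C2)[C@@H](O[Si](CC)(CC)CC)[C@@H](O[Si](CC)(CC)CC)c1ccc(OCc9ccccc9)c(OCc9ccccc9)c1 | intermediate
23 | lithium acetylide of 22 | [Li]C#C[C@H](c1c(OCc9ccccc9)cc(OCc9ccccc9)c2c1O[C@H](c1ccc(OCc9ccccc9)c(OCc9ccccc9)c1)[C@@H](OCc9ccccc9)C2)[C@@H](O[Si](CC)(CC)CC)[C@@H](O[Si](CC)(CC)CC)c1ccc(OCc9ccccc9)c(OCc9ccccc9)c1 | intermediate (not isolated)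
24 | lithium ynolate derived from 23 | [Li]OC#C[C@H](c1c(OCc9ccccc9)cc(OCc9ccccc9)c2c1O[C@H](c1ccc(OCc9ccccc9)c(OCc9ccccc9)c1)[C@@H](OCc9ccccc9)C2)[C@@H](O[Si](CC)(CC)CC)[C@@H](O[Si](CC)(CC)CC)c1ccc(OCc9ccccc9)c(OCc9ccccc9)c1 | intermediate (not isolated)
25 | (3R,4R,5S)-5-[3,4-bis(benzyloxy)phenyl]-3-(penta-O-benzylcatechin-8-yl)-4,5-bis(triethylsilyloxy)-1-(triisopropylsilyloxy)pent-1-yne | CC(C)[Si](C(C)C)(C(C)C)OC#C[C@H](c1c(OCc9ccccc9)cc(OCc9ccccc9)c2c1O[C@H](c1ccc(OCc9ccccc9)c(OCc9ccccc9)c1)[C@@H](OCc9ccccc9)C2)[C@@H](O[Si](CC)(CC)CC)[C@@H](O[Si](CC)(CC)CC)c1ccc(OCc9ccccc9)c(OCc9ccccc9)c1 | intermediate (precursor of the key step)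
26 | vinylketene from 8: 3-benzyloxy-2-(upper-unit-4β-yl)buta-1,3-dien-1-one | O=C(O[C@@H]1[C@@H](C(=C=O)C(OCc9ccccc9)=C)c2c(OCc9ccccc9)cc(OCc9ccccc9)cc2O[C@@H]1c1ccc(OCc9ccccc9)c(OCc9ccccc9)c1)c1cc(OCc9ccccc9)c(OCc9ccccc9)c(OCc9ccccc9)c1 | intermediate (not isolated)
27 | 4-(1-benzyloxyvinyl)-4-(upper-unit-4β-yl)-3-(triisopropylsilyloxy)-2-(central chain)cyclobut-2-en-1-one (quaternary carbon unassigned) | O=C(O[C@@H]1[C@@H](C2(C(OCc9ccccc9)=C)C(O[Si](C(C)C)(C(C)C)C(C)C)=C([C@H](c3c(OCc9ccccc9)cc(OCc9ccccc9)c4c3O[C@H](c3ccc(OCc9ccccc9)c(OCc9ccccc9)c3)[C@@H](OCc9ccccc9)C4)[C@@H](O[Si](CC)(CC)CC)[C@@H](O[Si](CC)(CC)CC)c3ccc(OCc9ccccc9)c(OCc9ccccc9)c3)C2=O)c2c(OCc9ccccc9)cc(OCc9ccccc9)cc2O[C@@H]1c1ccc(OCc9ccccc9)c(OCc9ccccc9)c1)c1cc(OCc9ccccc9)c(OCc9ccccc9)c(OCc9ccccc9)c1 | intermediate (not isolated)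
28 | dienylketene from 27 (central alkene geometry unassigned) | O=C(O[C@@H]1[C@@H](C(C(OCc9ccccc9)=C)=C(O[Si](C(C)C)(C(C)C)C(C)C)C(=C=O)[C@H](c3c(OCc9ccccc9)cc(OCc9ccccc9)c4c3O[C@H](c3ccc(OCc9ccccc9)c(OCc9ccccc9)c3)[C@@H](OCc9ccccc9)C4)[C@@H](O[Si](CC)(CC)CC)[C@@H](O[Si](CC)(CC)CC)c3ccc(OCc9ccccc9)c(OCc9ccccc9)c3)c2c(OCc9ccccc9)cc(OCc9ccccc9)cc2O[C@@H]1c1ccc(OCc9ccccc9)c(OCc9ccccc9)c1)c1cc(OCc9ccccc9)c(OCc9ccccc9)c(OCc9ccccc9)c1 | intermediate (not isolated)
29 | cyclohexa-2,4-dienone tautomer of 30 | O=C(O[C@@H]1[C@@H](C2=C(OCc9ccccc9)CC(=O)C([C@H](c3c(OCc9ccccc9)cc(OCc9ccccc9)c4c3O[C@H](c3ccc(OCc9ccccc9)c(OCc9ccccc9)c3)[C@@H](OCc9ccccc9)C4)[C@@H](O[Si](CC)(CC)CC)[C@@H](O[Si](CC)(CC)CC)c3ccc(OCc9ccccc9)c(OCc9ccccc9)c3)=C2O[Si](C(C)C)(C(C)C)C(C)C)c2c(OCc9ccccc9)cc(OCc9ccccc9)cc2O[C@@H]1c1ccc(OCc9ccccc9)c(OCc9ccccc9)c1)c1cc(OCc9ccccc9)c(OCc9ccccc9)c(OCc9ccccc9)c1 | intermediate (not isolated)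
30 | ring-A phenol of the central unit (C8a–OH free; C5–OSi(i-Pr)3; C7–OBn; upper unit at C6; chain with two OSiEt3 at C4a) | O=C(O[C@@H]1[C@@H](c2c(OCc9ccccc9)cc(O)c(c2O[Si](C(C)C)(C(C)C)C(C)C)[C@H](c2c(OCc9ccccc9)cc(OCc9ccccc9)c4c2O[C@H](c2ccc(OCc9ccccc9)c(OCc9ccccc9)c2)[C@@H](OCc9ccccc9)C4)[C@@H](O[Si](CC)(CC)CC)[C@@H](O[Si](CC)(CC)CC)c2ccc(OCc9ccccc9)c(OCc9ccccc9)c2)c2c(OCc9ccccc9)cc(OCc9ccccc9)cc2O[C@@H]1c1ccc(OCc9ccccc9)c(OCc9ccccc9)c1)c1cc(OCc9ccccc9)c(OCc9ccccc9)c(OCc9ccccc9)c1 | intermediate (product of the key step)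
31 | phenol-diol from 30 (both triethylsilyl groups removed) | O=C(O[C@@H]1[C@@H](c2c(OCc9ccccc9)cc(O)c(c2O[Si](C(C)C)(C(C)C)C(C)C)[C@H](c2c(OCc9ccccc9)cc(OCc9ccccc9)c4c2O[C@H](c2ccc(OCc9ccccc9)c(OCc9ccccc9)c2)[C@@H](OCc9ccccc9)C4)[C@@H](O)[C@@H](O)c2ccc(OCc9ccccc9)c(OCc9ccccc9)c2)c2c(OCc9ccccc9)cc(OCc9ccccc9)cc2O[C@@H]1c1ccc(OCc9ccccc9)c(OCc9ccccc9)c1)c1cc(OCc9ccccc9)c(OCc9ccccc9)c(OCc9ccccc9)c1 | intermediate
32 | protected trimer with closed central pyran ring, free central C3–OH, C5–OSi(i-Pr)3 | O=C(O[C@@H]1[C@@H](c2c(OCc9ccccc9)cc3c(c2O[Si](C(C)C)(C(C)C)C(C)C)[C@H](c2c(OCc9ccccc9)cc(OCc9ccccc9)c4c2O[C@H](c2ccc(OCc9ccccc9)c(OCc9ccccc9)c2)[C@@H](OCc9ccccc9)C4)[C@@H](O)[C@@H](c2ccc(OCc9ccccc9)c(OCc9ccccc9)c2)O3)c2c(OCc9ccccc9)cc(OCc9ccccc9)cc2O[C@@H]1c1ccc(OCc9ccccc9)c(OCc9ccccc9)c1)c1cc(OCc9ccccc9)c(OCc9ccccc9)c(OCc9ccccc9)c1 | intermediate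
33 | fully protected trimer bis-gallate (C5–OSi(i-Pr)3 on the central unit) | O=C(O[C@@H]1[C@@H](c2c(OCc9ccccc9)cc3c(c2O[Si](C(C)C)(C(C)C)C(C)C)[C@H](c2c(OCc9ccccc9)cc(OCc9ccccc9)c4c2O[C@H](c2ccc(OCc9ccccc9)c(OCc9ccccc9)c2)[C@@H](OCc9ccccc9)C4)[C@@H](OC(=O)c2cc(OCc9ccccc9)c(OCc9ccccc9)c(OCc9ccccc9)c2)[C@@H](c2ccc(OCc9ccccc9)c(OCc9ccccc9)c2)O3)c2c(OCc9ccccc9)cc(OCc9ccccc9)cc2O[C@@H]1c1ccc(OCc9ccccc9)c(OCc9ccccc9)c1)c1cc(OCc9ccccc9)c(OCc9ccccc9)c(OCc9ccccc9)c1 | intermediate
34 | octadeca-O-benzyl trimer bis-gallate with free C5–OH on the central unit | O=C(O[C@@H]1[C@@H](c2c(OCc9ccccc9)cc3c(c2O)[C@H](c2c(OCc9ccccc9)cc(OCc9ccccc9)c4c2O[C@H](c2ccc(OCc9ccccc9)c(OCc9ccccc9)c2)[C@@H](OCc9ccccc9)C4)[C@@H](OC(=O)c2cc(OCc9ccccc9)c(OCc9ccccc9)c(OCc9ccccc9)c2)[C@@H](c2ccc(OCc9ccccc9)c(OCc9ccccc9)c2)O3)c2c(OCc9ccccc9)cc(OCc9ccccc9)cc2O[C@@H]1c1ccc(OCc9ccccc9)c(OCc9ccccc9)c1)c1cc(OCc9ccccc9)c(OCc9ccccc9)c(OCc9ccccc9)c1 | intermediate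
35 | target | O=C(O[C@@H]1[C@@H](c2c(O)cc3c(c2O)[C@H](c2c(O)cc(O)c4c2O[C@H](c2ccc(O)c(O)c2)[C@@H](O)C4)[C@@H](OC(=O)c2cc(O)c(O)c(O)c2)[C@@H](c2ccc(O)c(O)c2)O3)c2c(O)cc(O)cc2O[C@@H]1c1ccc(O)c(O)c1)c1cc(O)c(O)c(O)c1 | target

## Step count and least certain steps

Total: 21 steps. Longest linear sequence: 15 steps (steps 7 to 21, from 12). The upper-unit branch is steps 1 to 5 and the lower-unit branch is step 6.

Step 16 (key step). The most likely failure is a slow [2+2] cycloaddition between a ketene with a very bulky α-substituent and a β-branched ynol ether. The vinylketene could then dimerise or acylate the phenolic product, and prolonged heating could cause loss of the silyl group from the ynol ether. The fallback takes the central ring A from the chiral pool and forces the 4→6 bond by bromine blocking; it sets out from 4, 5 and 11 and returns at 35. 4 is brominated at C8 with NBS to the 8-bromo gallate F1, which is oxidised with DDQ in the presence of 2-ethoxyethanol to the C4 ether F2. TMSOTf-promoted coupling of F2 with 11 gives the 4β→8 dimer F3. Of its two remaining ring A positions, C6 of the lower unit is the more electron-rich, because the central ring A is deactivated by its bromine, and it is brominated with NBS to give the dibromide F4. A second TMSOTf-promoted coupling, now with 5, can then occur only at C6 of the central unit and gives the protected trimer F5. Hydrogenolysis over Pd(OH)2/C in the presence of Et3N removes the benzyl groups and both bromine atoms and gives 35.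

Step 10. The risks are erosion of configuration at the propargylic carbon if the activated epoxide opens to a free cation before the arene arrives, competing attack at C6 of 11, and hydride-shift rearrangement of the epoxide. The fallback replaces the π-nucleophile by an organometallic one; it sets out from 11 and 15 and returns at 16. 11 is brominated with NBS to the 8-bromide F6. Bromine–lithium exchange (t-BuLi) followed by Et2AlCl gives the aryldiethylalane F7, which opens the diethylaluminium alkoxide of 15 (from Et3Al) at the distal, propargylic carbon with inversion. This is the known C3-selective opening of 2,3-epoxy alcohols by organoaluminium reagents, and it gives 16.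

Step 13. The risk is poor facial selectivity: partial chelation by magnesium or a steric preference of the bulky β-substituent could favour the 1,2-syn carbinol. The fallback uses reagent control; it sets out from 21 obtained as a mixture of C1 epimers and returns at 21. Dess–Martin oxidation gives the aryl ketone F8, and Corey–Bakshi–Shibata reduction with the (S)-oxazaborolidine and catecholborane at −78 °C, with the aryl group acting as the larger substituent, should give the (1S) carbinol 21.

Step 18. The risk is ionisation of the activated, electron-rich benzylic oxyphosphonium ion before the phenoxide attacks (loss of inversion and formation of the 2,3-trans ring), or closure through the neighbouring hydroxyl to an oxirane. The fallback keeps the leaving oxygen tethered; it sets out from 31 and returns at 32. Triethyl orthoformate and PPTS convert the 1,2-diol into the cyclic orthoformate F9. On warming, loss of ethanol gives a dioxolanylium ion that stays bonded to O3 while the phenol opens it at the benzylic carbon with inversion, giving the 3-O-formate F10. KHCO3 in methanol then removes the formate without touching the hindered gallate and gives 32.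

Step 4. The risks are alcoholysis of the strained dione by the liberated 2-ethoxyethanol and kinetic O-alkylation of the enol. The fallback is a direct dehydrogenative coupling that liberates no alcohol; it sets out from 4 and 6 and returns at 7. 4 is oxidised with DDQ in CH2Cl2 in the presence of 6, so that the C4 cation is intercepted at once by the enol; no new compound is involved.

## Further compounds

F1 | step 16 | 8-bromo derivative of 4 | O=C(O[C@@H]1Cc2c(OCc9ccccc9)cc(OCc9ccccc9)c(Br)c2O[C@@H]1c1ccc(OCc9ccccc9)c(OCc9ccccc9)c1)c1cc(OCc9ccccc9)c(OCc9ccccc9)c(OCc9ccccc9)c1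
F2 | step 16 | 8-bromo-4β-(2-ethoxyethoxy) derivative of 4 | O=C(O[C@@H]1[C@@H](OCCOCC)c2c(OCc9ccccc9)cc(OCc9ccccc9)c(Br)c2O[C@@H]1c1ccc(OCc9ccccc9)c(OCc9ccccc9)c1)c1cc(OCc9ccccc9)c(OCc9ccccc9)c(OCc9ccccc9)c1
F3 | step 16 | benzylated 8-bromo-epicatechin-3-O-gallate-(4β→8)-catechin | O=C(O[C@@H]1[C@@H](c2c(OCc9ccccc9)cc(OCc9ccccc9)c3c2O[C@H](c2ccc(OCc9ccccc9)c(OCc9ccccc9)c2)[C@@H](OCc9ccccc9)C3)c2c(OCc9ccccc9)cc(OCc9ccccc9)c(Br)c2O[C@@H]1c1ccc(OCc9ccccc9)c(OCc9ccccc9)c1)c1cc(OCc9ccccc9)c(OCc9ccccc9)c(OCc9ccccc9)c1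
F4 | step 16 | dibromide of F3 (Br at C8 of the gallate unit and at C6 of the catechin unit) | O=C(O[C@@H]1[C@@H](c2c(OCc9ccccc9)c(Br)c(OCc9ccccc9)c3c2O[C@H](c2ccc(OCc9ccccc9)c(OCc9ccccc9)c2)[C@@H](OCc9ccccc9)C3)c2c(OCc9ccccc9)cc(OCc9ccccc9)c(Br)c2O[C@@H]1c1ccc(OCc9ccccc9)c(OCc9ccccc9)c1)c1cc(OCc9ccccc9)c(OCc9ccccc9)c(OCc9ccccc9)c1
F5 | step 16 | benzylated dibromo trimer bis-gallate (4β→6 and 4β→8 linked) | O=C(O[C@@H]1[C@@H](c2c(OCc9ccccc9)c(Br)c3c(c2OCc9ccccc9)[C@H](c2c(OCc9ccccc9)c(Br)c(OCc9ccccc9)c4c2O[C@H](c2ccc(OCc9ccccc9)c(OCc9ccccc9)c2)[C@@H](OCc9ccccc9)C4)[C@@H](OC(=O)c2cc(OCc9ccccc9)c(OCc9ccccc9)c(OCc9ccccc9)c2)[C@@H](c2ccc(OCc9ccccc9)c(OCc9ccccc9)c2)O3)c2c(OCc9ccccc9)cc(OCc9ccccc9)cc2O[C@@H]1c1ccc(OCc9ccccc9)c(OCc9ccccc9)c1)c1cc(OCc9ccccc9)c(OCc9ccccc9)c(OCc9ccccc9)c1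
F6 | step 10 | 8-bromo-3,5,7,3',4'-penta-O-benzyl-(+)-catechin | Brc1c(OCc9ccccc9)cc(OCc9ccccc9)c2c1O[C@H](c1ccc(OCc9ccccc9)c(OCc9ccccc9)c1)[C@@H](OCc9ccccc9)C2
F7 | step 10 | diethyl(penta-O-benzylcatechin-8-yl)alane | CC[Al](CC)c1c(OCc9ccccc9)cc(OCc9ccccc9)c2c1O[C@H](c1ccc(OCc9ccccc9)c(OCc9ccccc9)c1)[C@@H](OCc9ccccc9)C2
F8 | step 13 | (2R,3R)-1-[3,4-bis(benzyloxy)phenyl]-3-(penta-O-benzylcatechin-8-yl)-2-(triethylsilyloxy)pent-4-yn-1-one | C#C[C@H](c1c(OCc9ccccc9)cc(OCc9ccccc9)c2c1O[C@H](c1ccc(OCc9ccccc9)c(OCc9ccccc9)c1)[C@@H](OCc9ccccc9)C2)[C@@H](O[Si](CC)(CC)CC)C(=O)c1ccc(OCc9ccccc9)c(OCc9ccccc9)c1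
F9 | step 18 | cyclic ethyl orthoformate of the 1,2-diol of 31 | O=C(O[C@@H]1[C@@H](c2c(OCc9ccccc9)cc(O)c(c2O[Si](C(C)C)(C(C)C)C(C)C)[C@H](c2c(OCc9ccccc9)cc(OCc9ccccc9)c4c2O[C@H](c2ccc(OCc9ccccc9)c(OCc9ccccc9)c2)[C@@H](OCc9ccccc9)C4)[C@H]5OC(OCC)O[C@H]5c2ccc(OCc9ccccc9)c(OCc9ccccc9)c2)c2c(OCc9ccccc9)cc(OCc9ccccc9)cc2O[C@@H]1c1ccc(OCc9ccccc9)c(OCc9ccccc9)c1)c1cc(OCc9ccccc9)c(OCc9ccccc9)c(OCc9ccccc9)c1
F10 | step 18 | 3-O-formate of 32 | O=C(O[C@@H]1[C@@H](c2c(OCc9ccccc9)cc3c(c2O[Si](C(C)C)(C(C)C)C(C)C)[C@H](c2c(OCc9ccccc9)cc(OCc9ccccc9)c4c2O[C@H](c2ccc(OCc9ccccc9)c(OCc9ccccc9)c2)[C@@H](OCc9ccccc9)C4)[C@@H](OC=O)[C@@H](c2ccc(OCc9ccccc9)c(OCc9ccccc9)c2)O3)c2c(OCc9ccccc9)cc(OCc9ccccc9)cc2O[C@@H]1c1ccc(OCc9ccccc9)c(OCc9ccccc9)c1)c1cc(OCc9ccccc9)c(OCc9ccccc9)c(OCc9ccccc9)c1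
F0 | step 4 | none | none
A1 | alternative 1 | C3 boronic ester (1,2-dicyclohexylethanediol ester) carrying the PMB ether and the diarylmethine C4 | B1(O[C@@H](C2CCCCC2)[C@H](C2CCCCC2)O1)[C@H](OCc2ccc(OC)cc2)[C@H](c2c(Br)cc(OCc9ccccc9)cc2OCc9ccccc9)c2c(OCc9ccccc9)cc(OCC=C)cc2OCc9ccccc9
A2 | alternative 1 | C2 boronic ester with the complete C2–C3–C4 triad of the upper unit | B1(O[C@@H](C2CCCCC2)[C@H](C2CCCCC2)O1)[C@H](c2ccc(OCc9ccccc9)c(OCc9ccccc9)c2)[C@H](OCc2ccc(OC)cc2)[C@H](c2c(Br)cc(OCc9ccccc9)cc2OCc9ccccc9)c2c(OCc9ccccc9)cc(OCC=C)cc2OCc9ccccc9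
A3 | alternative 2 | (2-hydroxy-4,6-dibenzyloxyphenyl)(4-allyloxy-2,6-dibenzyloxyphenyl)methanol | OC(c1c(O)cc(OCc9ccccc9)cc1OCc9ccccc9)c1c(OCc9ccccc9)cc(OCC=C)cc1OCc9ccccc9
A4 | alternative 2 | (Z)-2-[3,4-bis(benzyloxy)phenyl]ethenyl 3,4,5-tris(benzyloxy)benzoate | O=C(O/C=C\c1ccc(OCc9ccccc9)c(OCc9ccccc9)c1)c1cc(OCc9ccccc9)c(OCc9ccccc9)c(OCc9ccccc9)c1
A5 | alternative 2 | benzylated upper unit 3-O-gallate with a 4-allyloxy-2,6-dibenzyloxyphenyl group at C4 | O=C(O[C@@H]1[C@@H](c2c(OCc9ccccc9)cc(OCC=C)cc2OCc9ccccc9)c2c(OCc9ccccc9)cc(OCc9ccccc9)cc2O[C@@H]1c1ccc(OCc9ccccc9)c(OCc9ccccc9)c1)c1cc(OCc9ccccc9)c(OCc9ccccc9)c(OCc9ccccc9)c1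
A6 | alternative 3 | ortho-hydroxybenzylic carbinol: central ring A with the 3-O-allyl upper unit at C6 and a (penta-O-benzylcatechin-8-yl)hydroxymethyl group at C4a | C=CCO[C@@H]1[C@@H](c2c(OCc9ccccc9)cc(O)c(c2OCc9ccccc9)C(O)c2c(OCc9ccccc9)cc(OCc9ccccc9)c4c2O[C@H](c2ccc(OCc9ccccc9)c(OCc9ccccc9)c2)[C@@H](OCc9ccccc9)C4)c2c(OCc9ccccc9)cc(OCc9ccccc9)cc2O[C@@H]1c1ccc(OCc9ccccc9)c(OCc9ccccc9)c1
A7 | alternative 3 | trans-3-allyloxy-4-(catechin-8-yl)-3,4-dihydrocoumarin fused on the central ring A | C=CCO[C@@H]1[C@@H](c2c(OCc9ccccc9)cc3c(c2OCc9ccccc9)[C@H](c2c(OCc9ccccc9)cc(OCc9ccccc9)c4c2O[C@H](c2ccc(OCc9ccccc9)c(OCc9ccccc9)c2)[C@@H](OCc9ccccc9)C4)[C@@H](OCC=C)C(=O)O3)c2c(OCc9ccccc9)cc(OCc9ccccc9)cc2O[C@@H]1c1ccc(OCc9ccccc9)c(OCc9ccccc9)c1
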